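If each step on the way to the complex with four exchanged is pseudo-first-order in incoming ligand, its time constant scales inversely with that ligand. A flask then depends on ligand concentration times time, and I can translate any flask into an equivalent violet time: its ligand times its time, divided by the violet ligand.

| setting | ochre | violet | west | north-west | south |
|---|---|---|---|---|---|
| starting complex | 0.50 M | 0.50 M | 0.50 M | 0.50 M | 0.50 M |
| incoming ligand | 0.31 M | 2 M | 0.250 M | 0.750 M | 1.50 M |
| remark | run made earlier | run made earlier |  |  |  |
| time |  |  | 2.5 min | 2.5 min | 2.5 min |

| run | time / s | complex with four exchanged / % | complex with three exchanged / % |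
|---|---|---|---|
| ochre | 10.0 | 0.6 | 0 |
| ochre | 20.0 | 0.2 | 0 |
| ochre | 30.0 | 0 | 0.6 |
| ochre | 40.0 | 0 | 0.3 |
| ochre | 50.0 | 0 | 0 |
| ochre | 60.0 | 0.5 | 0.5 |
| ochre | 80.0 | 0 | 0.4 |
| violet | 10.0 | 0 | 0.3 |
| violet | 12.0 | 0.3 | 0 |
| violet | 20.0 | 0.2 | 1.1 |
| violet | 30.0 | 0.6 | 1.8 |
| violet | 50.0 | 2.8 | 1.9 |
| violet | 60.0 | 3.8 | 2.7 |
| violet | 80.0 | 6.8 | 4.5 |

(each reading ± 0.5 percentage points)

1. complex with four exchanged at the end, in percent of the starting complex charged, for each flask in turn (west, north-west, south)



I keep the ledger on the charged starting complex in violet at 80.0 s: 6.8% stands as complex with four exchanged, 4.5% as complex with three exchanged, and 88.7% is unread. These two read entries hold 0.204 M of the 2 M of incoming ligand, so I treat the ligand as nearly constant in my reckoning. The check is thin: ochre at 80.0 s reaches an equivalent violet time of 12.4 s, and the complex with four exchanged reads 0% there in ochre and 0.3% at 12.0 s in violet, both within the scatter of zero.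

In logarithms, the complex with four exchanged in violet rises from 50.0 s to 80.0 s with slope 1.89. The equivalent violet times are 18.8 s for west, 56.2 s for north-west and 112 s for south. My reckoning therefore gives 0.440%, 3.50% and 12.9%, the first lying below the scatter.

The forecast stands lower than these, with 0.1%, 1.3% and 10%, by “Scaling with L², plus a slower follow-on step and ligand depletion”.

The flasks give 0.0637%, 1.80% and 7.60%.

    starting complex + incoming ligand ⇌ leaving ligand + complex with one exchanged (K = 0.170, k = 0.0380 M⁻¹ s⁻¹)
    complex with one exchanged + incoming ligand ⇌ leaving ligand + complex with two exchanged (K = 0.990, k = 0.00360 M⁻¹ s⁻¹)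
    complex with two exchanged + incoming ligand ⇌ leaving ligand + complex with three exchanged (K = 1.50, k = 0.0170 M⁻¹ s⁻¹)
    complex with three exchanged + incoming ligand ⇌ leaving ligand + complex with four exchanged (K = 0.630, k = 0.0530 M⁻¹ s⁻¹)
    2 starting complex → homo dimer (k = 0.0250 M⁻¹ s⁻¹)

Between north-west and south, whose equivalent violet times differ by a factor of 1.99, the slope is 2.09, close to my 1.89. North-west still stands below my 3.50%, and part of that gap is the falling level of incoming ligand, of which 78% is left at the end. The same north-west run with the ligand held at its charge gives 2.91% instead of 1.80%. The length of the run is at most the largest single effect on north-west: at 25.0 min that flask holds 6.95%. South at 1.25 min has the same equivalent violet time, 56.2 s, and holds 3.03% as complex with four exchanged.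

All runs are simulated with made-up constants.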